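**Strategy.** The ten-membered carbocycle is closed at the C9–C10 bond (germacrane numbering: C9 is the ring CH2 between the acyloxy carbon C8 and the methyl-bearing alkene carbon C10). A vinyl group on C7 of a trans-disubstituted γ-lactone is diborated enantioselectively. Its primary C9–B bond then couples intramolecularly with a (Z)-alkenyl iodide at C10 in a Suzuki–Miyaura macrocyclisation, while the secondary C8–B bond survives as the masked 8-oxygen. The step exploits the homoallylic relation of O8 to the Z-C1=C10 alkene and takes that alkene's geometry from the iodide. The precursor is an open-chain geranyl-type dienyl iodide carrying the fully substituted lactone (C6, C7, C11 set) and a vicinal bis(boronate).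

Key step: step 11

Numbering used throughout: C6 lactone carbinol carbon, C7 ring-fusion carbon, C8 acyloxy carbon, C9 ring CH2, C10 methyl-bearing alkene carbon, C11 quaternary carbinol, C12 lactone carbonyl, C13 CH2O.

Assumption: the (S,S) enantiomer of ProPhenol (step 5) and the (R,R) enantiomer of the TADDOL-derived phosphonite (step 10) are taken to give the drawn configurations at C6 and C8; if either sense is opposite, the mirror-image ligand is used with no other change.

**Route**

Step 1
Reactants: 1 geranyl acetate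
Product: 3 (2E)-3-methyl-6-oxohex-2-en-1-yl acetate, via secondary ozonide 2 (not isolated)
Conditions: O3 (1 equiv), CH2Cl2, −78 °C; then Me2S, −78 °C to rt
Reagents that add atoms: ozone, [O-][O+]=O
Why: Chemoselective ozonolysis, since ozone attacks the electron-rich 6,7-alkene much faster than the 2,3-alkene deactivated by the allylic acetate, and the ozonide is reduced to the aldehyde.

Step 2
Reactants: 3 (2E)-3-methyl-6-oxohex-2-en-1-yl acetate; 4 ethyltriphenylphosphonium iodide
Product: 6 (2E,6Z)-7-iodo-3-methylocta-2,6-dien-1-yl acetate, via (1-iodoethyl)triphenylphosphonium iodide 5 (not isolated)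
Conditions: 4, n-BuLi, THF, 0 °C; I2, −78 °C; NaHMDS, −20 °C; then 3, −78 °C to rt
Reagents that add atoms: iodine, II
Why: Stork–Zhao–Smith olefination, in which the α-iodo ylide adds to the aldehyde under kinetic control to give the (Z)-2-iodoalkene (iodine cis to the chain), the future Z-C1=C10 geometry.

Step 3
Reactants: 6 (2E,6Z)-7-iodo-3-methylocta-2,6-dien-1-yl acetate
Product: 7 (2E,6Z)-7-iodo-3-methylocta-2,6-dien-1-ol
Conditions: K2CO3 (cat.), MeOH, rt
Reagents that add atoms: none
Why: Base-catalysed transesterification removes the acetate without touching the alkenyl iodide.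

Step 4
Reactants: 7 (2E,6Z)-7-iodo-3-methylocta-2,6-dien-1-ol
Product: 8 (2E,6Z)-7-iodo-3-methylocta-2,6-dienal
Conditions: MnO2, CH2Cl2, rt
Reagents that add atoms: none
Why: Allylic oxidation with MnO2 should give the enal with the E geometry retained.

Step 5
Reactants: 8 (2E,6Z)-7-iodo-3-methylocta-2,6-dienal; 9 methyl propiolate
Product: 10 methyl (4R,5E,9Z)-4-hydroxy-10-iodo-6-methylundeca-5,9-dien-2-ynoate
Conditions: Me2Zn, (S,S)-ProPhenol (20 mol %), toluene, 4 °C; aq. NH4Cl
Reagents that add atoms: none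
Why: Zinc–ProPhenol-catalysed asymmetric alkynylation of the enal with the zinc acetylide of 9 sets C6 by ligand control of the aldehyde face.

Step 6
Reactants: 10 methyl (4R,5E,9Z)-4-hydroxy-10-iodo-6-methylundeca-5,9-dien-2-ynoate
Product: 12 (5S)-5-[(1E,5Z)-6-iodo-2-methylhepta-1,5-dien-1-yl]furan-2(5H)-one, via Z-hydroxy enoate 11 (not isolated)
Conditions: H2 (1 atm), Pd/CaCO3 poisoned with Pb(OAc)2, quinoline, EtOAc, rt; then PPTS (cat.), CH2Cl2
Reagents that add atoms: none
Why: Lindlar semi-hydrogenation gives the Z-enoate whose hydroxyl is cis to the ester and lactonises to the butenolide, while the trisubstituted alkene and the alkenyl iodide should survive the poisoned catalyst.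

Step 7
Reactants: 12 (5S)-5-[(1E,5Z)-6-iodo-2-methylhepta-1,5-dien-1-yl]furan-2(5H)-one; 13 vinylmagnesium bromide
Product: 14 (4R,5S)-4-ethenyl-5-[(1E,5Z)-6-iodo-2-methylhepta-1,5-dien-1-yl]oxolan-2-one
Conditions: CuBr·SMe2 (20 mol %), THF, −78 °C; aq. NH4Cl
Reagents that add atoms: none
Why: Copper-catalysed conjugate addition of the vinyl Grignard reagent occurs anti to the C6 substituent of the butenolide, setting C7 trans to C6 (the future trans-fused lactone).

Step 8
Reactants: 14 (4R,5S)-4-ethenyl-5-[(1E,5Z)-6-iodo-2-methylhepta-1,5-dien-1-yl]oxolan-2-one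
Product: 15 (3R,4S,5S)-4-ethenyl-3-(hydroxymethyl)-5-[(1E,5Z)-6-iodo-2-methylhepta-1,5-dien-1-yl]oxolan-2-one
Conditions: LDA, THF, −78 °C; monomeric CH2O (gas, from cracked paraformaldehyde); AcOH quench
Reagents that add atoms: formaldehyde, C=O
Why: Aldol reaction of the lithium lactone enolate with formaldehyde introduces C13 anti to the C7 vinyl group (this C11 centre is set again in step 9).

Step 9
Reactants: 15 (3R,4S,5S)-4-ethenyl-3-(hydroxymethyl)-5-[(1E,5Z)-6-iodo-2-methylhepta-1,5-dien-1-yl]oxolan-2-one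
Product: 16 (3R,4R,5R)-4-ethenyl-3-hydroxy-3-(hydroxymethyl)-5-[(1E,5Z)-6-iodo-2-methylhepta-1,5-dien-1-yl]oxolan-2-one
Conditions: LDA (2.2 equiv), THF, −78 °C; 2-(phenylsulfonyl)-3-phenyloxaziridine, −78 °C; AcOH quench
Reagents that add atoms: 2-(phenylsulfonyl)-3-phenyloxaziridine, O=S(=O)(N1OC1c1ccccc1)c1ccccc1
Why: Davis oxidation of the alkoxide–enolate dianion delivers oxygen to C11 anti to the adjacent C7 vinyl group, so O11 ends trans to C8 and C13 cis, giving the quaternary (11R) centre.

Step 10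
Reactants: 16 (3R,4R,5R)-4-ethenyl-3-hydroxy-3-(hydroxymethyl)-5-[(1E,5Z)-6-iodo-2-methylhepta-1,5-dien-1-yl]oxolan-2-one
Product: 17 (3R,4R,5R)-4-[(1R)-1,2-bis(4,4,5,5-tetramethyl-1,3,2-dioxaborolan-2-yl)ethyl]-3-hydroxy-3-(hydroxymethyl)-5-[(1E,5Z)-6-iodo-2-methylhepta-1,5-dien-1-yl]oxolan-2-one
Conditions: B2pin2, Pt(dba)3 (3 mol %), (R,R)-3,5-diethylphenyl-TADDOL phenylphosphonite (6 mol %), THF, 60 °C
Reagents that add atoms: bis(pinacolato)diboron, CC1(C)OB(OC1(C)C)B1OC(C)(C)C(C)(C)O1
Why: Platinum-catalysed enantioselective diboration adds B–B syn across the only monosubstituted alkene (trisubstituted alkenes are inert) and sets C8 under ligand control, the C8 boron being the masked hydroxyl.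

Step 11
Reactants: 17 (3R,4R,5R)-4-[(1R)-1,2-bis(4,4,5,5-tetramethyl-1,3,2-dioxaborolan-2-yl)ethyl]-3-hydroxy-3-(hydroxymethyl)-5-[(1E,5Z)-6-iodo-2-methylhepta-1,5-dien-1-yl]oxolan-2-one
Product: 19 (1(10)Z,4E,6R,7R,8R,11R)-11,13-dihydroxy-8-(4,4,5,5-tetramethyl-1,3,2-dioxaborolan-2-yl)germacra-1(10),4-dien-12,6-olide, via ring-opened potassium carboxylate 18 (not isolated)
Conditions: Pd(OAc)2 (10 mol %), RuPhos (12 mol %), aq. KOH (4 equiv), THF/H2O 10:1, 70 °C, slow addition of 17 to 1 mM; then 1 M HCl to pH 3, rt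
Reagents that add atoms: none
Why: Zerovalent palladium inserts into the C10–I bond with retention of the Z geometry, hydroxide turns the vicinal bis(boronate) into a bridged ate complex that transmetalates only the primary C9–B bond, and reductive elimination from the eleven-membered palladacycle forms C9–C10. The closest known reactions are the diboration/cross-coupling of vicinal bis(boronates) with alkenyl halides and B-alkyl Suzuki–Miyaura macrocyclisations. The ten-membered carbocycle is closed end-to-end by this sp3–sp2 coupling with both ring alkenes already in place (4E from geranyl acetate, 1(10)Z from the iodide), so no alkene geometry is decided in the ring closure. No stereocentre is formed: C8 is carried through as the configurationally stable secondary boronate and C6, C7 and C11 are untouched, while the γ-lactone, opened reversibly by KOH to carboxylate 18, re-closes on acidification only onto O6 because O8 is still masked as C–B. The step needs primary-over-secondary C–B selectivity, secured by neighbouring-boronate activation and sterics, and cyclisation over oligomerisation, secured by slow addition at high dilution.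

Step 12
Reactants: 19 (1(10)Z,4E,6R,7R,8R,11R)-11,13-dihydroxy-8-(4,4,5,5-tetramethyl-1,3,2-dioxaborolan-2-yl)germacra-1(10),4-dien-12,6-olide
Product: 20 (1(10)Z,4E,6R,7R,8R,11R)-8,11,13-trihydroxygermacra-1(10),4-dien-12,6-olide
Conditions: 30% H2O2, pH 7 phosphate buffer, THF, 0 °C to rt
Reagents that add atoms: hydrogen peroxide, OO
Why: Oxidation of the secondary C–B bond proceeds by 1,2-migration with retention and should give the 8β-alcohol (8R) under near-neutral conditions that leave the lactone closed.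

Step 13
Reactants: 21 ethyl 2-(hydroxymethyl)acrylate
Product: 22 ethyl 2-{[(tert-butyldimethylsilyl)oxy]methyl}acrylate
Conditions: TBSCl, imidazole, DMF, rt
Reagents that add atoms: tert-butyldimethylsilyl chloride, CC(C)(C)[Si](C)(C)Cl
Why: Standard silylation of the primary allylic alcohol.

Step 14
Reactants: 22 ethyl 2-{[(tert-butyldimethylsilyl)oxy]methyl}acrylate; 23 cis-2-butene
Product: 24 ethyl (2E)-2-{[(tert-butyldimethylsilyl)oxy]methyl}but-2-enoate
Conditions: second-generation Hoveyda–Grubbs catalyst (5 mol %), excess 23, CH2Cl2, 40 °C (sealed tube)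
Reagents that add atoms: none
Why: Olefin cross-metathesis of the 1,1-disubstituted acrylate with 2-butene should give the trisubstituted enoate as the thermodynamically favoured E isomer (methyl trans to the ester).

Step 15
Reactants: 24 ethyl (2E)-2-{[(tert-butyldimethylsilyl)oxy]methyl}but-2-enoate
Product: 25 (2E)-2-{[(tert-butyldimethylsilyl)oxy]methyl}but-2-enoic acid
Conditions: LiOH, THF/MeOH/H2O, rt; then aq. HCl to pH 4
Reagents that add atoms: lithium hydroxide, [Li+].[OH-]
Why: Saponification of the ethyl ester leaves the primary silyl ether intact.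

Step 16
Reactants: 26 cis-but-2-ene-1,4-diol
Product: 27 (2Z)-1,4-bis[(tert-butyldimethylsilyl)oxy]but-2-ene
Conditions: TBSCl (2.2 equiv), imidazole, DMF, rt
Reagents that add atoms: tert-butyldimethylsilyl chloride, CC(C)(C)[Si](C)(C)Cl
Why: Standard bis-silylation of the diol.

Step 17
Reactants: 22 ethyl 2-{[(tert-butyldimethylsilyl)oxy]methyl}acrylate; 27 (2Z)-1,4-bis[(tert-butyldimethylsilyl)oxy]but-2-ene
Product: 28 ethyl (2E)-4-[(tert-butyldimethylsilyl)oxy]-2-{[(tert-butyldimethylsilyl)oxy]methyl}but-2-enoate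
Conditions: second-generation Hoveyda–Grubbs catalyst (5 mol %), CH2Cl2, 40 °C
Reagents that add atoms: none
Why: Cross-metathesis of the acrylate with the symmetrical cis-alkene transfers the silyloxyethylidene unit and should give the E enoate (CH2OTBS trans to the ester).

Step 18
Reactants: 28 ethyl (2E)-4-[(tert-butyldimethylsilyl)oxy]-2-{[(tert-butyldimethylsilyl)oxy]methyl}but-2-enoate
Product: 29 (2E)-4-[(tert-butyldimethylsilyl)oxy]-2-{[(tert-butyldimethylsilyl)oxy]methyl}but-2-enoic acid
Conditions: LiOH, THF/MeOH/H2O, rt; then aq. HCl to pH 4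
Reagents that add atoms: lithium hydroxide, [Li+].[OH-]
Why: Saponification of the ethyl ester with the silyl ethers retained.

Step 19
Reactants: 20 (1(10)Z,4E,6R,7R,8R,11R)-8,11,13-trihydroxygermacra-1(10),4-dien-12,6-olide; 25 (2E)-2-{[(tert-butyldimethylsilyl)oxy]methyl}but-2-enoic acid
Product: 30 13-O-[(2E)-2-{[(tert-butyldimethylsilyl)oxy]methyl}but-2-enoyl] ester of 20
Conditions: 25 (1.05 equiv), DCC, DMAP (cat.), CH2Cl2, −20 to 0 °C
Reagents that add atoms: none
Why: Steglich esterification at low temperature should acylate the primary C13–OH in preference to the hindered secondary C8–OH and the unreactive tertiary C11–OH.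

Step 20
Reactants: 30 13-O-acyl diol; 29 (2E)-4-[(tert-butyldimethylsilyl)oxy]-2-{[(tert-butyldimethylsilyl)oxy]methyl}but-2-enoic acid
Product: 31 8,13-di-O-acyl compound, all three side-chain hydroxyls as TBS ethers
Conditions: 29 (2 equiv), DCC, DMAP, CH2Cl2, rt
Reagents that add atoms: none
Why: Steglich esterification of the remaining secondary 8β-OH, the tertiary α-hydroxy lactone OH being too hindered to react.

Step 21
Reactants: 31 tris-TBS diester
Product: 32 target, (1(10)Z,4E,6R,7R,8R,11R)-11-hydroxy-8-{[(2E)-4-hydroxy-2-(hydroxymethyl)but-2-enoyl]oxy}-13-{[(2E)-2-(hydroxymethyl)but-2-enoyl]oxy}germacra-1(10),4-dien-12,6-olide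
Conditions: HF·pyridine, pyridine, THF, 0 °C to rt
Reagents that add atoms: none
Why: Buffered HF·pyridine should cleave the three primary silyl ethers without acyl migration or lactone opening.

**Compound list**

1 | geranyl acetate | CC(=O)OC/C=C(\C)CCC=C(C)C | starting material
2 | (2E)-5-(5,5-dimethyl-1,2,4-trioxolan-3-yl)-3-methylpent-2-en-1-yl acetate (secondary ozonide) | CC(=O)OC/C=C(\C)CCC1OOC(C)(C)O1 | intermediate (not isolated)
3 | (2E)-3-methyl-6-oxohex-2-en-1-yl acetate | CC(=O)OC/C=C(\C)CCC=O | intermediate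
4 | ethyltriphenylphosphonium iodide | CC[P+](c1ccccc1)(c1ccccc1)c1ccccc1.[I-] | starting material
5 | (1-iodoethyl)triphenylphosphonium iodide | CC(I)[P+](c1ccccc1)(c1ccccc1)c1ccccc1.[I-] | intermediate (not isolated)
6 | (2E,6Z)-7-iodo-3-methylocta-2,6-dien-1-yl acetate | CC(=O)OC/C=C(\C)CC/C=C(/C)I | intermediate
7 | (2E,6Z)-7-iodo-3-methylocta-2,6-dien-1-ol | OC/C=C(\C)CC/C=C(/C)I | intermediate
8 | (2E,6Z)-7-iodo-3-methylocta-2,6-dienal | O=C/C=C(\C)CC/C=C(/C)I | intermediate
9 | methyl propiolate | C#CC(=O)OC | starting material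
10 | methyl (4R,5E,9Z)-4-hydroxy-10-iodo-6-methylundeca-5,9-dien-2-ynoate | COC(=O)C#C[C@H](O)/C=C(\C)CC/C=C(/C)I | intermediate
11 | methyl (2Z,4S,5E,9Z)-4-hydroxy-10-iodo-6-methylundeca-2,5,9-trienoate | COC(=O)/C=C\[C@H](O)/C=C(\C)CC/C=C(/C)I | intermediate (not isolated)
12 | (5S)-5-[(1E,5Z)-6-iodo-2-methylhepta-1,5-dien-1-yl]furan-2(5H)-one | O=C1C=C[C@@H](/C=C(\C)CC/C=C(/C)I)O1 | intermediate
13 | vinylmagnesium bromide | C=C[Mg]Br | starting material
14 | (4R,5S)-4-ethenyl-5-[(1E,5Z)-6-iodo-2-methylhepta-1,5-dien-1-yl]oxolan-2-one | O=C1O[C@H](/C=C(\C)CC/C=C(/C)I)[C@@H](C=C)C1 | intermediate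
15 | (3R,4S,5S)-4-ethenyl-3-(hydroxymethyl)-5-[(1E,5Z)-6-iodo-2-methylhepta-1,5-dien-1-yl]oxolan-2-one | O=C1O[C@H](/C=C(\C)CC/C=C(/C)I)[C@@H](C=C)[C@@H]1CO | intermediate
16 | (3R,4R,5R)-4-ethenyl-3-hydroxy-3-(hydroxymethyl)-5-[(1E,5Z)-6-iodo-2-methylhepta-1,5-dien-1-yl]oxolan-2-one | O=C1O[C@H](/C=C(\C)CC/C=C(/C)I)[C@@H](C=C)[C@@]1(O)CO | intermediate
17 | (3R,4R,5R)-4-[(1R)-1,2-bis(4,4,5,5-tetramethyl-1,3,2-dioxaborolan-2-yl)ethyl]-3-hydroxy-3-(hydroxymethyl)-5-[(1E,5Z)-6-iodo-2-methylhepta-1,5-dien-1-yl]oxolan-2-one | O=C1O[C@H](/C=C(\C)CC/C=C(/C)I)[C@@H]([C@H](B2OC(C)(C)C(C)(C)O2)CB2OC(C)(C)C(C)(C)O2)[C@@]1(O)CO | intermediate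
18 | potassium 2,3-dihydroxy-2-[(3E,7Z)-2-hydroxy-4,8-dimethyl-10-(4,4,5,5-tetramethyl-1,3,2-dioxaborolan-2-yl)cyclodeca-3,7-dien-1-yl]propanoate (hydroxy-carboxylate form of 19, same configurations) | [K+].[O-]C(=O)[C@](O)(CO)[C@H]1[C@H](O)/C=C(\C)CC/C=C(/C)C[C@H]1B2OC(C)(C)C(C)(C)O2 | intermediate (not isolated)
19 | (1(10)Z,4E,6R,7R,8R,11R)-11,13-dihydroxy-8-(4,4,5,5-tetramethyl-1,3,2-dioxaborolan-2-yl)germacra-1(10),4-dien-12,6-olide | OC[C@@]1(O)C(=O)O[C@@H]2/C=C(\C)CC/C=C(/C)C[C@@H](B3OC(C)(C)C(C)(C)O3)[C@H]21 | intermediate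
20 | (1(10)Z,4E,6R,7R,8R,11R)-8,11,13-trihydroxygermacra-1(10),4-dien-12,6-olide | OC[C@@]1(O)C(=O)O[C@@H]2/C=C(\C)CC/C=C(/C)C[C@@H](O)[C@H]21 | intermediate
21 | ethyl 2-(hydroxymethyl)acrylate | C=C(CO)C(=O)OCC | starting material
22 | ethyl 2-{[(tert-butyldimethylsilyl)oxy]methyl}acrylate | C=C(CO[Si](C)(C)C(C)(C)C)C(=O)OCC | intermediate
23 | cis-2-butene | C/C=C\C | starting material
24 | ethyl (2E)-2-{[(tert-butyldimethylsilyl)oxy]methyl}but-2-enoate | C/C=C(\CO[Si](C)(C)C(C)(C)C)C(=O)OCC | intermediate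
25 | (2E)-2-{[(tert-butyldimethylsilyl)oxy]methyl}but-2-enoic acid | C/C=C(\CO[Si](C)(C)C(C)(C)C)C(=O)O | intermediate
26 | cis-but-2-ene-1,4-diol | OC/C=C\CO | starting material
27 | (2Z)-1,4-bis[(tert-butyldimethylsilyl)oxy]but-2-ene | CC(C)(C)[Si](C)(C)OC/C=C\CO[Si](C)(C)C(C)(C)C | intermediate
28 | ethyl (2E)-4-[(tert-butyldimethylsilyl)oxy]-2-{[(tert-butyldimethylsilyl)oxy]methyl}but-2-enoate | CCOC(=O)/C(=C/CO[Si](C)(C)C(C)(C)C)CO[Si](C)(C)C(C)(C)C | intermediate
29 | (2E)-4-[(tert-butyldimethylsilyl)oxy]-2-{[(tert-butyldimethylsilyl)oxy]methyl}but-2-enoic acid | OC(=O)/C(=C/CO[Si](C)(C)C(C)(C)C)CO[Si](C)(C)C(C)(C)C | intermediate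
30 | 13-O-[(2E)-2-{[(tert-butyldimethylsilyl)oxy]methyl}but-2-enoyl] ester of 20 | C/C=C(\CO[Si](C)(C)C(C)(C)C)C(=O)OC[C@@]1(O)C(=O)O[C@@H]2/C=C(\C)CC/C=C(/C)C[C@@H](O)[C@H]21 | intermediate
31 | 8-O-[(2E)-4-(TBS-oxy)-2-(TBS-oxymethyl)but-2-enoyl] ester of 30 | C/C=C(\CO[Si](C)(C)C(C)(C)C)C(=O)OC[C@@]1(O)C(=O)O[C@@H]2/C=C(\C)CC/C=C(/C)C[C@@H](OC(=O)/C(=C/CO[Si](C)(C)C(C)(C)C)CO[Si](C)(C)C(C)(C)C)[C@H]21 | intermediate
32 | CNP0360446.1, (1(10)Z,4E,6R,7R,8R,11R)-11-hydroxy-8-{[(2E)-4-hydroxy-2-(hydroxymethyl)but-2-enoyl]oxy}-13-{[(2E)-2-(hydroxymethyl)but-2-enoyl]oxy}germacra-1(10),4-dien-12,6-olide | C/C=C(\CO)C(=O)OC[C@@]1(O)C(=O)O[C@@H]2/C=C(\C)CC/C=C(/C)C[C@@H](OC(=O)/C(=C/CO)CO)[C@H]21 | target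

**Count.** Total: 21 steps. Longest linear sequence: 15 steps (steps 1–12 and 19–21); the two side-chain acids take 6 further steps (13–18).

**Steps most likely to fail**

Step 11 (ring closure). Oligomerisation, protodeboronation of the primary C–B bond or β-boryl elimination may outrun cyclisation to the ten-membered ring. Fallback: from 17, both C–B bonds would be oxidised (H2O2, pH 7 buffer) to the tetraol F1. The unhindered primary C9–OH would then be sulfonylated selectively (2,4,6-triisopropylbenzenesulfonyl chloride, pyridine; the neopentyl C13–OH is slower) and closed with K2CO3 to the terminal epoxide F2. A nickel-catalysed reductive ring closure of the alkenyl iodide onto the epoxide (NiCl2·glyme, 2,2'-bipyridine, NaI co-catalyst, Zn, Et3N·HCl, DMPU) would form C9–C10 again: iodide opens the epoxide at C9 and the C9 radical is captured by the alkenylnickel species. This would give the free 8-alcohol directly and rejoin the route at 20.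

Step 10 (diboration). The zerovalent platinum may insert into the C–I bond, or a mismatched ligand–substrate pairing may give poor facial selectivity at C8.

Step 9 (α-hydroxylation). The dianion may lose formaldehyde by retro-aldol cleavage or enolise incompletely. Fallback: from 15, mesylation and elimination (MsCl, Et3N; then DBU) would give the α-methylene lactone F3. Nucleophilic epoxidation (t-BuOOH, DBU) would close the oxirane onto C11 anti to the C7 vinyl group to give the spiro-epoxide F4. Acid-catalysed hydrolysis at the primary C13 (dilute HClO4, THF/H2O) would leave the C11–O bond untouched and return to 16.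

**Further compounds**

F1 | step 11 | tetraol: 4-(1,2-dihydroxyethyl) analogue of 16, both C–B bonds of 17 replaced by OH with retention | O=C1O[C@H](/C=C(\C)CC/C=C(/C)I)[C@@H]([C@H](O)CO)[C@@]1(O)CO
F2 | step 11 | terminal epoxide: 4-(oxiran-2-yl) analogue of 16, C8 configured as in F1 | O=C1O[C@H](/C=C(\C)CC/C=C(/C)I)[C@@H]([C@H]2CO2)[C@@]1(O)CO
F3 | step 9 | α-methylene lactone: (4S,5R)-4-ethenyl-5-[(1E,5Z)-6-iodo-2-methylhepta-1,5-dien-1-yl]-3-methylideneoxolan-2-one | O=C1O[C@H](/C=C(\C)CC/C=C(/C)I)[C@@H](C=C)C1=C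
F4 | step 9 | spiro-epoxide of F3 at C11–C13, epoxide oxygen trans to the C7 vinyl group | O=C1O[C@H](/C=C(\C)CC/C=C(/C)I)[C@@H](C=C)[C@@]12CO2
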